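Cutting the dibenzofuran C–C bond between the ring A carbon that sits between the benzylic carbon and the oxygen-bearing carbon and the ring B carbon ortho to that oxygen and para to its ethylene arm is the central disconnection. The A–O–B ether oxygen already holds these two carbons 1,5 to each other, so a Pd-catalysed C–H arylation from a ring A bromide should, in one operation, forge the biaryl bond, close the furan ring and contract the macrocycle from 19 to 18 members. Its precursor is the unstrained 19-membered bis(diaryl ether) bis(bibenzyl) dimethyl ether with bromine on that ring A carbon, built by Chan–Lam and SNAr etherifications, Wittig union and McMurry closure.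

Key step: step 11

Remark: the target has no stereocentre, and both stilbene intermediates are carried as E/Z mixtures because step 10 saturates both double bonds. Ring letters: A is the bromo/methoxy ring, B the ring ether-linked to A, C the isovanillate ring, D the para-phenylene ring.

Step 1
Reactants: 1 3-hydroxy-5-methoxybenzaldehyde (ring A); 2 3-(methoxycarbonyl)phenylboronic acid (ring B)
Product: 3 methyl 3-(3-formyl-5-methoxyphenoxy)benzoate
Conditions: 2 (2 equiv), Cu(OAc)2 (1 equiv), pyridine (5 equiv), 4 Å MS, CH2Cl2, air, rt
Reagents that add atoms: none
Why: Chan–Lam O-arylation, in which the aryl group passes from boron to copper and C–O reductive elimination from trivalent copper gives the diaryl ether at room temperature, where the aldehyde and the ester are inert and air returns the copper to Cu(OAc)2.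

Step 2
Reactants: 3 methyl 3-(3-formyl-5-methoxyphenoxy)benzoate
Product: 4 methyl 3-(2-bromo-3-formyl-5-methoxyphenoxy)benzoate
Conditions: NBS (1.05 equiv), MeCN, 0 °C to rt, dark
Reagents that add atoms: N-bromosuccinimide, O=C1CCC(=O)N1Br
Why: Electrophilic aromatic bromination should take place only on the doubly oxygenated ring A (ring B is deactivated by its ester) and at the carbon para to the methoxy group, the stronger of the two oxygen donors, which is the carbon between the formyl and aryloxy groups, as 3,5-dialkoxybenzaldehydes are known to brominate at C2.

Step 3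
Reactants: 5 methyl isovanillate (methyl 3-hydroxy-4-methoxybenzoate, ring C); 6 4-fluorobenzaldehyde (ring D)
Product: 7 methyl 3-(4-formylphenoxy)-4-methoxybenzoate
Conditions: K2CO3 (2 equiv), DMF, 130 °C
Reagents that add atoms: none
Why: Nucleophilic aromatic substitution (addition–elimination), in which the phenoxide of 5 displaces the fluoride that is activated by the para formyl group.

Step 4
Reactants: 7 methyl 3-(4-formylphenoxy)-4-methoxybenzoate
Product: 8 methyl 3-[4-(hydroxymethyl)phenoxy]-4-methoxybenzoate
Conditions: NaBH4, MeOH/THF, 0 °C
Reagents that add atoms: none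
Why: Chemoselective borohydride reduction, since NaBH4 reduces the aldehyde at 0 °C and leaves the aryl methyl ester untouched.

Step 5
Reactants: 8 methyl 3-[4-(hydroxymethyl)phenoxy]-4-methoxybenzoate
Product: 9 {4-[2-methoxy-5-(methoxycarbonyl)phenoxy]benzyl}triphenylphosphonium bromide
Conditions: PPh3·HBr (1.1 equiv), MeCN, reflux
Reagents that add atoms: triphenylphosphine hydrobromide, [Br-].c1ccc(cc1)[PH+](c1ccccc1)c1ccccc1
Why: Acid-promoted benzylic substitution, in which the protonated alcohol, activated by the para aryloxy group, is displaced and trapped by triphenylphosphine, so the phosphonium salt forms directly without a separate benzylic bromide.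

Step 6
Reactants: 4 methyl 3-(2-bromo-3-formyl-5-methoxyphenoxy)benzoate; 9 {4-[2-methoxy-5-(methoxycarbonyl)phenoxy]benzyl}triphenylphosphonium bromide
Product: 11 open-chain bromo stilbene diester methyl 3-(2-bromo-5-methoxy-3-{2-[4-(2-methoxy-5-(methoxycarbonyl)phenoxy)phenyl]ethenyl}phenoxy)benzoate as an E/Z mixture, via ring D benzylidenetriphenylphosphorane 10 (not isolated)
Conditions: K2CO3 (3 equiv), 18-crown-6 (cat.), CH2Cl2, reflux
Reagents that add atoms: none
Why: Wittig olefination with a semi-stabilised benzylic ylide generated by solid carbonate, conditions mild enough for both methyl esters and the aryl bromide, and the alkene geometry is irrelevant because the double bond is saturated in step 10.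

Step 7
Reactants: 11 open-chain bromo stilbene diester
Product: 12 open-chain bromo stilbene diol (both CO2Me groups converted to CH2OH, E/Z mixture)
Conditions: i-Bu2AlH (6 equiv), CH2Cl2, −78 to 0 °C; aq. KNaC4H4O6 work-up
Reagents that add atoms: none
Why: Hydride reduction of both aryl esters to benzylic alcohols with i-Bu2AlH, which at low temperature does not touch the aryl bromide or the stilbene.

Step 8
Reactants: 12 open-chain bromo stilbene diol
Product: 13 open-chain bromo stilbene dialdehyde (formyl groups on ring B and ring C, E/Z mixture)
Conditions: Dess–Martin periodinane (2.5 equiv), NaHCO3, CH2Cl2, rt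
Reagents that add atoms: none
Why: Dess–Martin oxidation of the two benzylic alcohols stops cleanly at the aldehyde and is compatible with the stilbene, the aryl bromide and the diaryl ethers.

Step 9
Reactants: 13 open-chain bromo stilbene dialdehyde
Product: 14 19-membered bromo bis-stilbene macrocycle (rings B and C joined by CH=CH, E/Z mixture at both alkenes)
Conditions: TiCl4 (10 equiv), Zn (20 equiv), pyridine, THF, reflux; 13 added over 12 h by syringe pump (final 2 mM)
Reagents that add atoms: none
Why: Intramolecular McMurry coupling, in which low-valent titanium couples the two aryl aldehydes to a titanium-bound pinacolate and deoxygenates it to the alkene, with slow addition favouring ring closure and with aryl bromides normally surviving TiCl4/Zn.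

Step 10
Reactants: 14 19-membered bromo bis-stilbene macrocycle
Product: 15 19-membered bromo bis(diaryl ether) bis(bibenzyl) macrocycle (both bridges CH2CH2, bromine on ring A between the benzylic carbon and the aryloxy carbon)
Conditions: TsNHNH2 (20 equiv, in portions), NaOAc (20 equiv), DME/H2O, reflux
Reagents that add atoms: none
Why: Diimide reduction, in which diimide generated from the sulfonyl hydrazide delivers two hydrogens to each stilbene double bond in a concerted way and, unlike hydrogenation over palladium, cannot cleave the aryl C–Br bond.

Step 11
Reactants: 15 19-membered bromo bis(diaryl ether) bis(bibenzyl) macrocycle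
Product: 16 asterelin A dimethyl ether (18-membered dibenzofuran-containing macrocycle)
Conditions: Pd(OAc)2 (10 mol %), PCy3·HBF4 (20 mol %), PivOH (30 mol %), K2CO3 (3 equiv), DMA, 130 °C, 5 mM, argon
Reagents that add atoms: none
Why: Zerovalent palladium, formed from Pd(OAc)2 and PCy3, inserts into the ring A C–Br bond, bromide is exchanged for pivalate, and carboxylate-assisted concerted metalation–deprotonation of the ring B C–H ortho to the ether oxygen gives a six-membered diaryl palladacycle whose reductive elimination forms the biaryl bond. The closest known reaction type is the Pd-catalysed intramolecular direct arylation of 2-bromodiaryl ethers to dibenzofurans, applied here inside a macrocycle. The furan ring is closed in a formal 5-exo mode onto ring B, and the 18-membered ring arises by transannular contraction of the existing 19-membered ring and not by macrocyclisation, so the only new cost is the strain of bringing rings A and B into one plane, paid in an irreversible step. No stereocentre is created. The step needs site selectivity: on ring A the bromine fixes the carbon; on ring B the C–H para to the ethylene arm is unhindered and leads to the 18-membered product, whereas the C–H between oxygen and arm is flanked by two substituents and would give a bay-bridged 16-membered ring; the ortho C–H of ring D, reachable through the ethylene tether by a seven-membered palladacycle, would force ring D into a meta-bridged 15-membered ring and should therefore not compete. High dilution suppresses intermolecular arylation and the bulky electron-rich phosphine helps insertion into the doubly ortho-substituted bromide.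

Step 12
Reactants: 16 asterelin A dimethyl ether
Product: 17 asterelin A
Conditions: BBr3 (6 equiv), CH2Cl2, −78 °C to rt; then H2O
Reagents that add atoms: none
Why: Lewis-acid-mediated O-demethylation, in which BBr3 cleaves both aryl methyl ethers through bromide attack on the activated methyl groups while the diaryl ether and dibenzofuran C–O bonds, which offer no sp3 carbon for attack, remain intact.

Compound list
1 | 3-hydroxy-5-methoxybenzaldehyde (ring A) | COc1cc(O)cc(C=O)c1 | starting material
2 | 3-(methoxycarbonyl)phenylboronic acid (ring B) | COC(=O)c1cccc(B(O)O)c1 | starting material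
3 | methyl 3-(3-formyl-5-methoxyphenoxy)benzoate | COC(=O)c1cccc(Oc2cc(OC)cc(C=O)c2)c1 | intermediate
4 | methyl 3-(2-bromo-3-formyl-5-methoxyphenoxy)benzoate | COC(=O)c1cccc(Oc2cc(OC)cc(C=O)c2Br)c1 | intermediate
5 | methyl isovanillate (methyl 3-hydroxy-4-methoxybenzoate, ring C) | COC(=O)c1ccc(OC)c(O)c1 | starting material
6 | 4-fluorobenzaldehyde (ring D) | O=Cc1ccc(F)cc1 | starting material
7 | methyl 3-(4-formylphenoxy)-4-methoxybenzoate | COC(=O)c1ccc(OC)c(Oc2ccc(C=O)cc2)c1 | intermediate
8 | methyl 3-[4-(hydroxymethyl)phenoxy]-4-methoxybenzoate | COC(=O)c1ccc(OC)c(Oc2ccc(CO)cc2)c1 | intermediate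
9 | {4-[2-methoxy-5-(methoxycarbonyl)phenoxy]benzyl}triphenylphosphonium bromide | COC(=O)c1ccc(OC)c(Oc2ccc(C[P+](c3ccccc3)(c3ccccc3)c3ccccc3)cc2)c1.[Br-] | intermediate
10 | ring D benzylidenetriphenylphosphorane (ylide of 9, not isolated) | COC(=O)c1ccc(OC)c(Oc2ccc(C=P(c3ccccc3)(c3ccccc3)c3ccccc3)cc2)c1 | intermediate
11 | open-chain bromo stilbene diester, methyl 3-(2-bromo-5-methoxy-3-{2-[4-(2-methoxy-5-(methoxycarbonyl)phenoxy)phenyl]ethenyl}phenoxy)benzoate, E/Z mixture | COC(=O)c1cccc(Oc2cc(OC)cc(C=Cc3ccc(Oc4cc(C(=O)OC)ccc4OC)cc3)c2Br)c1 | intermediate
12 | open-chain bromo stilbene diol (CH2OH on ring B and on ring C), E/Z mixture | OCc1cccc(Oc2cc(OC)cc(C=Cc3ccc(Oc4cc(CO)ccc4OC)cc3)c2Br)c1 | intermediate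
13 | open-chain bromo stilbene dialdehyde (CHO on ring B and on ring C), E/Z mixture | O=Cc1cccc(Oc2cc(OC)cc(C=Cc3ccc(Oc4cc(C=O)ccc4OC)cc3)c2Br)c1 | intermediate
14 | 19-membered bromo bis-stilbene macrocycle, E/Z mixture at both alkenes | COc1cc2c(Br)c(c1)Oc1cccc(c1)C=Cc1ccc(OC)c(c1)Oc1ccc(cc1)C=C2 | intermediate
15 | 19-membered bromo bis(diaryl ether) bis(bibenzyl) macrocycle | COc1cc2c(Br)c(c1)Oc1cccc(c1)CCc1ccc(OC)c(c1)Oc1ccc(cc1)CC2 | intermediate
16 | asterelin A dimethyl ether | COc1cc2c3c(c1)oc1cc(ccc13)CCc1ccc(OC)c(c1)Oc1ccc(cc1)CC2 | intermediate
17 | asterelin A | Oc1cc2c3c(c1)oc1cc(ccc13)CCc1ccc(O)c(c1)Oc1ccc(cc1)CC2 | target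

Total step count: 12
Longest linear sequence: 10 steps (steps 3, 4, 5, 6, 7, 8, 9, 10, 11 and 12, from 5 and 6)

Steps most likely to fail

Step 11. The palladated ring A may be reduced to the debrominated macrocycle, or may arylate a second molecule, if the strain of flattening rings A and B inside the ring slows the transannular C–H cleavage. The fallback sets out from 4 and comes back at 16; it forms the dibenzofuran before any macrocycle exists. Bromo aldehyde 4 is cyclised in the open-chain series with Pd(OAc)2, PCy3·HBF4, PivOH and K2CO3 in DMA at 120 °C, where the less hindered ring B C–H para to the ester should react, to give methyl 9-formyl-7-methoxydibenzofuran-3-carboxylate F1. Wittig reaction of F1 with phosphonium salt 9 (K2CO3, 18-crown-6, CH2Cl2) should give the dibenzofuran stilbene diester F2. Reduction with i-Bu2AlH gives the dibenzofuran stilbene diol F3, and Dess–Martin oxidation gives the dibenzofuran stilbene dialdehyde F4. McMurry coupling (TiCl4, Zn, pyridine, THF, high dilution) then closes the 18-membered ring directly to the dibenzofuran bis-stilbene macrocycle F5. With no halogen left, hydrogenation of F5 over Pd/C in EtOAc/THF saturates both alkenes and gives 16.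

Step 9. Intermolecular coupling to oligomers, arrest at the pinacol stage, or partial reductive loss of bromine by low-valent titanium may erode the ring closure. The fallback sets out from 13 and comes back at 14; it replaces reductive carbonyl coupling by olefin metathesis. Double Wittig methylenation of 13 (methyltriphenylphosphonium bromide, KOt-Bu, THF, 0 °C) gives the bromo stilbene bis-styrene F6. Ring-closing metathesis of F6 with the second-generation Grubbs catalyst in dilute toluene (2 mM, 60 °C) expels ethylene and closes the B/C bridge to give 14. The two terminal styrenes should react far faster than the internal, ortho-bromo-substituted stilbene, which should remain a spectator.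

Step 2. Discrimination between the carbon para to methoxy and the carbon para to aryloxy may be incomplete, giving regioisomeric bromides that are hard to separate. The regiochemistry of 4 should be checked by NOE and HMBC before the material is carried on. The fallback sets out from 3 and comes back at 4; it lets a free hydroxyl group, a much stronger para director, steer the halogen. Demethylation of 3 with BBr3 (CH2Cl2, −78 to 0 °C) gives methyl 3-(3-formyl-5-hydroxyphenoxy)benzoate F7. NBS in MeCN at 0 °C brominates para to the hydroxyl group, between the formyl and aryloxy groups, to give methyl 3-(2-bromo-3-formyl-5-hydroxyphenoxy)benzoate F8. Methylation with MeI and K2CO3 in acetone then gives 4 and would also re-esterify any acid formed during the demethylation.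

Further compounds
F1 | step 11 | methyl 9-formyl-7-methoxydibenzofuran-3-carboxylate | COC(=O)c1ccc2c(c1)oc1cc(OC)cc(C=O)c12
F2 | step 11 | dibenzofuran stilbene diester (E/Z mixture) | COC(=O)c1ccc2c(c1)oc1cc(OC)cc(C=Cc3ccc(Oc4cc(C(=O)OC)ccc4OC)cc3)c12
F3 | step 11 | dibenzofuran stilbene diol (E/Z mixture) | OCc1ccc2c(c1)oc1cc(OC)cc(C=Cc3ccc(Oc4cc(CO)ccc4OC)cc3)c12
F4 | step 11 | dibenzofuran stilbene dialdehyde (E/Z mixture) | O=Cc1ccc2c(c1)oc1cc(OC)cc(C=Cc3ccc(Oc4cc(C=O)ccc4OC)cc3)c12
F5 | step 11 | 18-membered dibenzofuran bis-stilbene macrocycle (E/Z mixture at both alkenes) | COc1cc2c3c(c1)oc1cc(ccc13)C=Cc1ccc(OC)c(c1)Oc1ccc(cc1)C=C2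
F6 | step 9 | bromo stilbene bis-styrene (vinyl groups on ring B and ring C, E/Z mixture at the internal alkene) | C=Cc1cccc(Oc2cc(OC)cc(C=Cc3ccc(Oc4cc(C=C)ccc4OC)cc3)c2Br)c1
F7 | step 2 | methyl 3-(3-formyl-5-hydroxyphenoxy)benzoate | COC(=O)c1cccc(Oc2cc(O)cc(C=O)c2)c1
F8 | step 2 | methyl 3-(2-bromo-3-formyl-5-hydroxyphenoxy)benzoate | COC(=O)c1cccc(Oc2cc(O)cc(C=O)c2Br)c1
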